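(All runs were computed for an exercise; noise was put on by code.)

In a one-step world each substrate that goes becomes target, and a clock tells the whole story. Monday's and Wednesday's runs stop short of that, and two chemists argue over how far this flask does.

| setting | Monday's | Wednesday's | flask |
|---|---|---|---|
| substrate | 0.54 M | 1.2 M | 0.80 M |
| reagent in the second phase | 2 M | 2 M | 2.00 M |
| remark | run made earlier | run made earlier |  |
| time |  |  | 40 min |
| volume of the second phase over the first |  |  | 1.0 |

| run | time / min | target / % | substrate / % |
|---|---|---|---|
| Monday's | 3.00 | 6.2 | 94.0 |
| Monday's | 10.0 | 37.3 | 60.1 |
| Monday's | 15.0 | 57.6 | 36.7 |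
| Monday's | 25.0 | 81.1 | 11.4 |
| Monday's | 40.0 | 89.7 | 0.7 |
| Monday's | 50.0 | 90.7 | 0.8 |
| Wednesday's | 8.00 | 20.9 | 72.4 |
| Wednesday's | 15.0 | 39.8 | 48.1 |
| Wednesday's | 25.0 | 58.6 | 24.8 |
| Wednesday's | 30.0 | 63.5 | 15.7 |
| Wednesday's | 40.0 | 70.9 | 5.9 |
| Wednesday's | 50.0 | 74.1 | 1.2 |

(readings scatter by 0.5 percentage points)

- the target standing at 40 min, as a percentage of the substrate charged
- the change that raises the amount of target at 40 min, in percent of the substrate charged most ("none" if none brings more than 2 percentage points) (east / south / none)
- amount of target at 40 min, in percent of the substrate charged, after south

- east: doubling the amount of reagent in the second phase, all else as stated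
- south: doubling the transfer coefficient of the reagent in the second phase, all else as stated

- in the second phase: reagent in the second phase; everything else is in the first
- charges count per volume of the first phase; a concentration in a rate is the amount of a species over the volume of its own phase; every rate counts per litre of the first phase
- the earlier runs hold the two phases in the same ratio of volumes as the flask asked about

Both follow one molecule of substrate to its fork, where it becomes target or something else. They count the target made per substrate used up. At 40.0 min the readings give 0.903 in Monday's run and 0.753 in Wednesday's. A straight line in c(substrate) between the runs puts the substrate left in this flask at 2.75%.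

The first chemist sees one step with a small fixed loss. This flask's charge lies nearer Monday's, so he takes Monday's figure and gets 87.8% target.

The second chemist notes that the figure is lower at the higher charge, so she draws the same straight line through it. My own reckoning follows hers: the fork share for this flask, target made per substrate used up (the selectivity), is 0.844, which gives 82.1% target. With that share held, a change can add at most 2.3 percentage points, by finishing the substrate left.

The forecast takes her side with 83.5%, above my figure. It names none as the best change and gives 84.5% after south, holding that “Loss tracks the main rate, so faster transfer barely changes selectivity”.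

The flask gives 83.2% target with 2.5% substrate left, a fork share of 0.853. The best change is east, worth 7.9 points; south gives 89.0%, worth 5.8 points.

    reagent in the reaction phase ⇌ reagent in the second phase, rate k1*([reagent in the reaction phase] - [reagent in the second phase]/K1) per volume of the first phase (partition coefficient = 0.488, kL = 2.70 × 10⁻⁴ s⁻¹)
    substrate + reagent in the reaction phase → target (k = 0.00422 M⁻¹ s⁻¹)
    substrate + target → side product (k = 2.34 × 10⁻⁴ M⁻¹ s⁻¹)
    reagent in the reaction phase ⇌ dormant form (K = 0.301, k = 2.02 × 10⁻⁴ s⁻¹)
    2 substrate → homo dimer (k = 4.24 × 10⁻⁵ M⁻¹ s⁻¹)

His number lies 4.6 points above the flask. His fixed share has its region towards Monday's charge: at c(substrate) 0.610 M, with the reagent and the time held, this flask's answer has moved by 5 points. Her share of 0.844 stood close to the flask's 0.853 as charged, but it did not carry over to south: south's gain is more than the ceiling, and after south the target alone is 89.0% of the charge, more than 0.844. The same flask read at 15 min has 42% substrate left, so the fork share gives 49.0% target, and it holds 49.5%.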